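**Plan**
- The O2–C3(OH)–C4(H) part of the lactone ring is the hydrate of the C3=C4 enol double bond of a flat 3-acyloxymethyl-4,5-dimethylisocoumarin. In that isocoumarin the C4 and C5 methyl groups are forced together in the ring plane, so adding H to C4 and O to C3 relieves strain and creates both stereocentres.
- Retrosynthesis: cut C4–H and the ring O–C3 bond (loss of water gives isocoumarin 22), then the CH2O–C(=O) ester bond to ring B, then O2–C1 and C3–C4 (lateral acylation of an o-ethylbenzoate), then the C4–CH3 and C8a–C1 bonds.
- Forward: ring A is elaborated to o-ethylbenzoate 9, the C3 chain is joined by lateral lithiation and acylation, and the lactone ring is closed as the enol lactone (step 7). The ring B acid (three steps from 16) is attached by Mitsunobu esterification, and the lactone ring is opened and re-closed onto C3 in the last step.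
- Stereochemistry: C4 (S) comes from enzyme-controlled protonation of the enol on its Re face. C3 (R) follows by thermodynamic equilibration of the hemiketal (3-OH axial and trans to the 4-methyl).

Key step: step 13

Assumption: the hemiketal carbon C3 equilibrates through the open keto acid, so only C4 has to be set kinetically and C3 settles to the trans (3R) arrangement found in the target.

**Route**

Step 1
Reactants: 1 2,4-dimethoxy-6-methylbenzaldehyde
Product: 3 1,5-dimethoxy-2,3-dimethylbenzene, via hydrazone 2 (not isolated)
Conditions: N2H4·H2O, KOH, diethylene glycol, 130 then 200 °C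
Reagents that add atoms: none
Why: Wolff–Kishner reduction (Huang-Minlon procedure) takes the aryl aldehyde through hydrazone 2 to the methyl group under basic conditions, which avoids the Friedel–Crafts diarylmethane formation that an acidic reduction would invite on this electron-rich ring.

Step 2
Reactants: 3 1,5-dimethoxy-2,3-dimethylbenzene
Product: 5 2,4-dimethoxy-5,6-dimethylbenzaldehyde, via iminium chloride 4 (not isolated)
Conditions: POCl3, DMF, 0 to 80 °C; then ice-water
Reagents that add atoms: N,N-dimethylformamide CN(C)C=O; water O
Why: Vilsmeier–Haack formylation should go para to one methoxy group and ortho to the other (the position next to the C-methyl), as it does for 3,5-dimethoxytoluene, because the position between the two methoxy groups is the more encumbered one; hydrolysis of iminium salt 4 on work-up gives the aldehyde.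

Step 3
Reactants: 5 2,4-dimethoxy-5,6-dimethylbenzaldehyde
Product: 6 2,4-dimethoxy-5,6-dimethylbenzoic acid
Conditions: NaClO2, NaH2PO4, 2-methylbut-2-ene, t-BuOH/H2O, rt
Reagents that add atoms: sodium chlorite [Na+].[O-]Cl=O
Why: Pinnick oxidation converts the hindered aldehyde into the acid without touching the ring methyl groups, and the alkene scavenger removes HOCl before it can chlorinate the electron-rich ring.

Step 4
Reactants: 6 2,4-dimethoxy-5,6-dimethylbenzoic acid
Product: 7 methyl 2,4-dimethoxy-5,6-dimethylbenzoate
Conditions: MeI, K2CO3, DMF, rt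
Reagents that add atoms: iodomethane CI
Why: SN2 alkylation of the carboxylate esterifies a di-ortho-substituted benzoic acid that would resist Fischer esterification.

Step 5
Reactants: 7 methyl 2,4-dimethoxy-5,6-dimethylbenzoate
Product: 9 methyl 2-ethyl-4,6-dimethoxy-3-methylbenzoate, via benzylic lithium species 8 (not isolated)
Conditions: LiN(iPr)2, THF, −78 °C; then MeI, −78 to 0 °C
Reagents that add atoms: iodomethane CI
Why: Lateral lithiation of an o-toluate removes a proton only from the methyl group ortho to the ester (the anion is an extended ester enolate, the meta methyl is not acidified), and C-methylation of 8 gives the ethyl group that becomes C4 and its methyl.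

Step 6
Reactants: 9 methyl 2-ethyl-4,6-dimethoxy-3-methylbenzoate; 10 2-(benzyloxy)-N-methoxy-N-methylacetamide
Product: 13 methyl 2-[4-(benzyloxy)-3-oxobutan-2-yl]-4,6-dimethoxy-3-methylbenzoate (racemic), via benzylic lithium species 11 (not isolated), via lithium hemiaminal adduct 12 (not isolated)
Conditions: LiN(iPr)2, THF, −78 °C; then 10, −78 to −40 °C; then 1 M HCl, 0 °C
Reagents that add atoms: none
Why: A second lateral lithiation at the benzylic CH2 gives anion 11, and its acylation by the Weinreb amide stops at the chelated adduct 12, so the enolisable ketone appears only on acidic work-up; the new stereocentre is racemic and is erased in step 7.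

Step 7
Reactants: 13 methyl 2-[4-(benzyloxy)-3-oxobutan-2-yl]-4,6-dimethoxy-3-methylbenzoate
Product: 14 3-[(benzyloxy)methyl]-6,8-dimethoxy-4,5-dimethyl-1H-isochromen-1-one
Conditions: p-toluenesulfonic acid monohydrate (cat.), toluene, reflux, 4 Å molecular sieves
Reagents that add atoms: none
Why: Acid-catalysed enol lactonisation, the standard closure of 2-(2-oxoalkyl)benzoates to isocoumarins, should close the 6-membered lactone ring through the ketone enol oxygen and the ortho ester, with methanol removed by the sieves to drive the reaction.

Step 8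
Reactants: 14 3-[(benzyloxy)methyl]-6,8-dimethoxy-4,5-dimethyl-1H-isochromen-1-one
Product: 15 8-hydroxy-3-(hydroxymethyl)-6-methoxy-4,5-dimethyl-1H-isochromen-1-one
Conditions: BCl3, pentamethylbenzene, CH2Cl2, −78 to 0 °C; then aq. NaHCO3
Reagents that add atoms: none
Why: Lewis-acid ether cleavage with BCl3 should remove the benzyl group (pentamethylbenzene traps the benzyl cation so that C7 is not benzylated) and, directed by the lactone carbonyl, only the peri 8-methyl ether, leaving the 6-methoxy group that the target keeps.

Step 9
Reactants: 16 methyl 2,4-dihydroxy-3,6-dimethylbenzoate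
Product: 17 methyl 3-formyl-4,6-dihydroxy-2,5-dimethylbenzoate
Conditions: Cl2CHOMe, TiCl4, CH2Cl2, 0 °C to rt; then 1 M HCl
Reagents that add atoms: dichloromethyl methyl ether COC(Cl)Cl; water O
Why: Rieche formylation of the phenol can occur only at the single free ring position of 16, which is ortho to one hydroxyl and para to the other.

Step 10
Reactants: 17 methyl 3-formyl-4,6-dihydroxy-2,5-dimethylbenzoate
Product: 19 methyl 2,4-dihydroxy-3,5,6-trimethylbenzoate, via benzylic alcohol 18 (not isolated)
Conditions: Et3SiH, CF3CO2H, CH2Cl2, 0 °C to rt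
Reagents that add atoms: none
Why: Ionic hydrogenation should work because the ortho and para hydroxyl groups stabilise the benzylic cation formed from alcohol 18, Et3SiH reduces it to the methyl group, and the fully substituted ring leaves no position for diarylmethane formation.

Step 11
Reactants: 19 methyl 2,4-dihydroxy-3,5,6-trimethylbenzoate
Product: 21 2,4-dihydroxy-3,5,6-trimethylbenzoic acid, via acylium hydrogen sulfate 20 (not isolated)
Conditions: conc. H2SO4, 0 °C to rt; then ice-water
Reagents that add atoms: water O
Why: Hydrolysis of a di-ortho-substituted benzoate by the acylium (AAC1) pathway should give the acid on cold aqueous quench of 20 without the heating that decarboxylates 2,4-dihydroxybenzoic acids, and ring sulfonation is excluded because every ring position is substituted.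

Step 12
Reactants: 15 8-hydroxy-3-(hydroxymethyl)-6-methoxy-4,5-dimethyl-1H-isochromen-1-one; 21 2,4-dihydroxy-3,5,6-trimethylbenzoic acid
Product: 22 (8-hydroxy-6-methoxy-4,5-dimethyl-1-oxo-1H-isochromen-3-yl)methyl 2,4-dihydroxy-3,5,6-trimethylbenzoate
Conditions: PPh3, DIAD, THF, 0 °C to rt
Reagents that add atoms: none
Why: In this Mitsunobu esterification the primary allylic alcohol of 15 is activated and displaced by the carboxylate of 21, the most acidic OH present, so the hindered acid carbonyl is never attacked and the chelated or flanked phenols stay free, as in Mitsunobu esterifications of unprotected 2,4-dihydroxybenzoic acids.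

Step 13
Reactants: 22 (8-hydroxy-6-methoxy-4,5-dimethyl-1-oxo-1H-isochromen-3-yl)methyl 2,4-dihydroxy-3,5,6-trimethylbenzoate
Product: 24 [(3R,4S)-3,8-dihydroxy-6-methoxy-4,5-dimethyl-1-oxo-3,4-dihydro-1H-isochromen-3-yl]methyl 2,4-dihydroxy-3,5,6-trimethylbenzoate, via keto acid 23 (not isolated)
Conditions: esterase (a serine carboxylesterase, its identity fixed by a screen for the 4S product), 0.1 M phosphate buffer pH 6.5/DMSO 9:1, 20 °C; then citric acid to pH 3, EtOAc
Reagents that add atoms: water O
Why: Proposed new method: the active-site serine should add to the enol-lactone carbonyl C1 of 22 (isocoumarins are known to acylate serine hydrolases this way), which unmasks the C3–C4 enol while the aroyl group is held in the chiral pocket; proton delivery to the Re face of C4 by the catalytic histidine then fixes the 4S centre, and water cleaves the acyl-enzyme to release keto acid 23. The closest known reaction type is the esterase- or lipase-catalysed hydrolysis of acyclic enol esters with enantioface-selective protonation to α-chiral ketones, which has not been shown on an enol lactone that recloses as a lactol. The ring closes by 6-exo-trig addition of the carboxyl oxygen to the C3 ketone, and because this hemiketalisation is reversible C3 is set thermodynamically: with C4 fixed as S, the isomer with the 3-hydroxyl axial (anomeric effect) and trans to the pseudo-axial 4-methyl, which is 3R, should predominate. C4 is therefore controlled by the enzyme and C3 by C4. The step needs chemoselectivity for the lactone over the ring B ester and must not racemise C4: the lactone is an activated enol ester held planar, whereas the ring B ester is a twisted di-ortho-substituted benzoate of a primary alcohol, and working at pH 6.5 with prompt acidification keeps the enolisable keto acid short-lived. Hydration should be downhill because the planar isocoumarin presses the C4 and C5 methyl groups together.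

**Compound list**

1 | 2,4-dimethoxy-6-methylbenzaldehyde | COc1cc(C)c(C=O)c(OC)c1 | starting material
2 | (E)-[(2,4-dimethoxy-6-methylphenyl)methylidene]hydrazine (hydrazone of 1, formed in situ) | COc1cc(C)c(/C=N/N)c(OC)c1 | intermediate
3 | 1,5-dimethoxy-2,3-dimethylbenzene | COc1cc(C)c(C)c(OC)c1 | intermediate
4 | [(2,4-dimethoxy-5,6-dimethylphenyl)methylidene]dimethyliminium chloride (formed in situ) | COc1cc(OC)c(C=[N+](C)C)c(C)c1C.[Cl-] | intermediate
5 | 2,4-dimethoxy-5,6-dimethylbenzaldehyde | COc1cc(OC)c(C=O)c(C)c1C | intermediate
6 | 2,4-dimethoxy-5,6-dimethylbenzoic acid | COc1cc(OC)c(C(=O)O)c(C)c1C | intermediate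
7 | methyl 2,4-dimethoxy-5,6-dimethylbenzoate | COC(=O)c1c(OC)cc(OC)c(C)c1C | intermediate
8 | [2-(methoxycarbonyl)-3,5-dimethoxy-6-methylphenyl]methyllithium (formed in situ) | COC(=O)c1c(OC)cc(OC)c(C)c1C[Li] | intermediate
9 | methyl 2-ethyl-4,6-dimethoxy-3-methylbenzoate | COC(=O)c1c(OC)cc(OC)c(C)c1CC | intermediate
10 | 2-(benzyloxy)-N-methoxy-N-methylacetamide | CON(C)C(=O)COCc1ccccc1 | starting material
11 | 1-[2-(methoxycarbonyl)-3,5-dimethoxy-6-methylphenyl]ethyllithium (racemic, formed in situ) | COC(=O)c1c(OC)cc(OC)c(C)c1C(C)[Li] | intermediate
12 | lithium 1-(benzyloxy)-3-[2-(methoxycarbonyl)-3,5-dimethoxy-6-methylphenyl]-2-[methoxy(methyl)amino]butan-2-olate (diastereomer mixture, formed in situ) | COC(=O)c1c(OC)cc(OC)c(C)c1C(C)C(O[Li])(COCc1ccccc1)N(C)OC | intermediate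
13 | methyl 2-[4-(benzyloxy)-3-oxobutan-2-yl]-4,6-dimethoxy-3-methylbenzoate (racemic) | COC(=O)c1c(OC)cc(OC)c(C)c1C(C)C(=O)COCc1ccccc1 | intermediate
14 | 3-[(benzyloxy)methyl]-6,8-dimethoxy-4,5-dimethyl-1H-isochromen-1-one | COc1cc(OC)c2c(c1C)C(C)=C(COCc1ccccc1)OC2=O | intermediate
15 | 8-hydroxy-3-(hydroxymethyl)-6-methoxy-4,5-dimethyl-1H-isochromen-1-one | COc1cc(O)c2c(c1C)C(C)=C(CO)OC2=O | intermediate
16 | methyl 2,4-dihydroxy-3,6-dimethylbenzoate | COC(=O)c1c(C)cc(O)c(C)c1O | starting material
17 | methyl 3-formyl-4,6-dihydroxy-2,5-dimethylbenzoate | COC(=O)c1c(C)c(C=O)c(O)c(C)c1O | intermediate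
18 | methyl 4,6-dihydroxy-3-(hydroxymethyl)-2,5-dimethylbenzoate (formed in situ) | COC(=O)c1c(C)c(CO)c(O)c(C)c1O | intermediate
19 | methyl 2,4-dihydroxy-3,5,6-trimethylbenzoate | COC(=O)c1c(C)c(C)c(O)c(C)c1O | intermediate
20 | 2,4-dihydroxy-3,5,6-trimethylbenzoylium hydrogen sulfate (formed in situ) | [O+]#Cc1c(C)c(C)c(O)c(C)c1O.OS(=O)(=O)[O-] | intermediate
21 | 2,4-dihydroxy-3,5,6-trimethylbenzoic acid | OC(=O)c1c(C)c(C)c(O)c(C)c1O | intermediate
22 | (8-hydroxy-6-methoxy-4,5-dimethyl-1-oxo-1H-isochromen-3-yl)methyl 2,4-dihydroxy-3,5,6-trimethylbenzoate | COc1cc(O)c2c(c1C)C(C)=C(COC(=O)c1c(C)c(C)c(O)c(C)c1O)OC2=O | intermediate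
23 | 2-[(2S)-4-[(2,4-dihydroxy-3,5,6-trimethylbenzoyl)oxy]-3-oxobutan-2-yl]-6-hydroxy-4-methoxy-3-methylbenzoic acid (formed in situ) | COc1cc(O)c(C(=O)O)c(c1C)[C@H](C)C(=O)COC(=O)c1c(C)c(C)c(O)c(C)c1O | intermediate
24 | [(3R,4S)-3,8-dihydroxy-6-methoxy-4,5-dimethyl-1-oxo-3,4-dihydro-1H-isochromen-3-yl]methyl 2,4-dihydroxy-3,5,6-trimethylbenzoate (CNP0157156.2) | COc1cc(O)c2c(c1C)[C@H](C)[C@](O)(COC(=O)c1c(C)c(C)c(O)c(C)c1O)OC2=O | target

**Step count and risks**

Total step count: 13. Longest linear sequence: 10 steps (steps 1 to 8, then 12 and 13); the ring B acid takes steps 9 to 11.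

Steps most likely to fail:

1. Step 13. The protonation at C4 may show poor facial selectivity, the hindered aroyl-enzyme may deacylate too slowly for turnover, or the open keto acid may racemise before it closes.
 Fallback, from 22 back to 24, by known chemistry: the enol lactone is opened with LiOH in aqueous THF at 0 °C (standard alkaline hydrolysis of isocoumarins; the ring B ester, a di-ortho-substituted benzoate carrying two phenoxides under these conditions, should survive). Acidification to pH 3 gives the racemic keto acid 2-[4-[(2,4-dihydroxy-3,5,6-trimethylbenzoyl)oxy]-3-oxobutan-2-yl]-6-hydroxy-4-methoxy-3-methylbenzoic acid F1. This closes under the same thermodynamic control to the racemic trans lactol F2. Preparative HPLC on a chiral stationary phase (amylose or cellulose carbamate, non-protic acidic eluent) then gives 24, and the (3S,4R) enantiomer is discarded.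

2. Step 6. Deprotonation and acylation at the secondary benzylic position may be sluggish, because the planar anion suffers allylic strain between its methyl group and the flanking ester and 3-methyl, and proton transfer from the α-CH2 of the amide may quench it.
 Fallback, from 7 back to 13, reversing the order of the two C–C bond formations: the unhindered primary lithium species 8 (already made from 7 in step 5) is acylated with 10. Through the lithium hemiaminal adduct F3 and acidic work-up this gives the ketone methyl 2-[3-(benzyloxy)-2-oxopropyl]-4,6-dimethoxy-3-methylbenzoate F4. Its doubly activated benzylic CH2 is then C-methylated (KOC(CH3)3, MeI, THF, −78 °C) to give 13.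

3. Step 12. Chemoselectivity of the Mitsunobu activation may be lost (O-alkylation of a phenol, or slow attack by the hindered carboxylate with decomposition of the activated allylic alcohol).
 Fallback, from 15 back to 22, separating activation from esterification: an Appel reaction (CBr4, PPh3, CH2Cl2, 0 °C) converts 15 into 3-(bromomethyl)-8-hydroxy-6-methoxy-4,5-dimethyl-1H-isochromen-1-one F5. The carboxylate of 21, formed selectively with KHCO3 in DMF at rt, then displaces the allylic bromide in an SN2 alkylation to give 22.

Further compounds
F1 | step 13 | 2-[4-[(2,4-dihydroxy-3,5,6-trimethylbenzoyl)oxy]-3-oxobutan-2-yl]-6-hydroxy-4-methoxy-3-methylbenzoic acid (racemic) | COc1cc(O)c(C(=O)O)c(c1C)C(C)C(=O)COC(=O)c1c(C)c(C)c(O)c(C)c1O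
F2 | step 13 | racemic trans lactol, (3R,4S) and (3S,4R) in equal parts | COc1cc(O)c2c(c1C)[C@H](C)[C@](O)(COC(=O)c1c(C)c(C)c(O)c(C)c1O)OC2=O.COc1cc(O)c2c(c1C)[C@@H](C)[C@@](O)(COC(=O)c1c(C)c(C)c(O)c(C)c1O)OC2=O
F3 | step 6 | lithium 1-(benzyloxy)-3-[2-(methoxycarbonyl)-3,5-dimethoxy-6-methylphenyl]-2-[methoxy(methyl)amino]propan-2-olate | COC(=O)c1c(OC)cc(OC)c(C)c1CC(O[Li])(COCc1ccccc1)N(C)OC
F4 | step 6 | methyl 2-[3-(benzyloxy)-2-oxopropyl]-4,6-dimethoxy-3-methylbenzoate | COC(=O)c1c(OC)cc(OC)c(C)c1CC(=O)COCc1ccccc1
F5 | step 12 | 3-(bromomethyl)-8-hydroxy-6-methoxy-4,5-dimethyl-1H-isochromen-1-one | COc1cc(O)c2c(c1C)C(C)=C(CBr)OC2=O
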